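The 7-hydroxyl is freed last from a benzyl ether. The lactone C2=O is traced back to the C2 methylene of an isoflav-3-ene, and the C3=C4 bond of that alkene, through a C4 alcohol, to the C4 ketone of an isoflavone.
The central cut opens ring C of the isoflavone at O1–C2 and returns the aryl bond C3–C6' to the neighbouring carbon. This gives a 2'-hydroxychalcone with the chroman on Cβ, which is cut at Cα=Cβ into an acetophenone (ring A) and a chroman aldehyde (ring B fused to dihydropyran ring D).
Enabling feature: C6' of ring B has the ring D oxygen O1' (on C8a') para and the C5' methoxy group ortho, so ring B bridges to a well-stabilised phenonium ion and migrates very readily.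
Forward order: ring D (steps 1 and 2), union of the two halves (step 5), aryl shift with closure of ring C (step 6), exchange of the oxidation levels of C4 and C2 (steps 7 to 9), debenzylation (step 10).
Stereochemistry: the target has no stereocentre, and the sp3 centres that arise on the way are transient, need no control and are erased.

Key step: step 6

Assumption: 2',4'-dihydroxy-6'-methoxyacetophenone is taken as a purchasable compound, and all sp3 centres formed on the way are racemic and uncontrolled, so their SMILES carry no stereo descriptors.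

Step 1
Reactants: 1 2,4-dihydroxybenzaldehyde; 2 3-methylbut-2-enal
Product: 3 5-hydroxy-2,2-dimethyl-2H-chromene-6-carbaldehyde
Conditions: Ca(OH)2, MeOH, rt
Reagents that add atoms: none
Why: In this formal [3+3] chromenylation (aldol-type C-alkylation, loss of water, oxa-6π electrocyclisation) the phenoxide attacks the enal through C3, the carbon between the two oxygens, and the ring closes through the free 4-oxygen because the 2-hydroxyl stays hydrogen-bonded to the formyl group, which should give the angular chromene.

Step 2
Reactants: 3 5-hydroxy-2,2-dimethyl-2H-chromene-6-carbaldehyde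
Product: 4 5-hydroxy-2,2-dimethylchroman-6-carbaldehyde
Conditions: H2 (1 atm), 10% Pd/C, EtOAc, rt
Reagents that add atoms: none
Why: In this heterogeneous catalytic hydrogenation the cis-disubstituted styrene-type C3=C4 bond is saturated quickly, whereas the formyl group, deactivated by two donor oxygens and by its hydrogen bond to the 5-hydroxyl, reacts far more slowly, so stopping after one equivalent of H2 should give 4.

Step 3
Reactants: 4 5-hydroxy-2,2-dimethylchroman-6-carbaldehyde
Product: 5 5-methoxy-2,2-dimethylchroman-6-carbaldehyde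
Conditions: MeI, K2CO3, DMF, 40 °C
Reagents that add atoms: iodomethane, CI
Why: This is a Williamson etherification in which the only acidic site of 4, the chelated phenol, is deprotonated in the polar aprotic solvent and methylated at oxygen.

Step 4
Reactants: 6 1-(2,4-dihydroxy-6-methoxyphenyl)ethan-1-one (2',4'-dihydroxy-6'-methoxyacetophenone)
Product: 7 1-[4-(benzyloxy)-2-hydroxy-6-methoxyphenyl]ethan-1-one
Conditions: BnBr (1.05 equiv), K2CO3, acetone, reflux
Reagents that add atoms: benzyl bromide, BrCc1ccccc1
Why: In this Williamson etherification the 2'-hydroxyl is held in a strong hydrogen bond to the acetyl oxygen and is less acidic and less nucleophilic, so one equivalent of benzyl bromide should react only at the free 4'-hydroxyl.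

Step 5
Reactants: 5 5-methoxy-2,2-dimethylchroman-6-carbaldehyde; 7 1-[4-(benzyloxy)-2-hydroxy-6-methoxyphenyl]ethan-1-one
Product: 8 (E)-1-[4-(benzyloxy)-2-hydroxy-6-methoxyphenyl]-3-(5-methoxy-2,2-dimethylchroman-6-yl)prop-2-en-1-one
Conditions: 50% aq KOH, EtOH, rt; then dilute HCl, 0 °C
Reagents that add atoms: none
Why: In this Claisen–Schmidt condensation 5 cannot enolise and 7 has a single enolisable position, the E1cB dehydration gives the more stable E-enone, and the phenoxide form of the 2'-oxygen in strong base holds back closure to the flavanone.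

Step 6
Reactants: 8 (E)-1-[4-(benzyloxy)-2-hydroxy-6-methoxyphenyl]-3-(5-methoxy-2,2-dimethylchroman-6-yl)prop-2-en-1-one
Product: 11 7-(benzyloxy)-5-methoxy-3-(5-methoxy-2,2-dimethylchroman-6-yl)-4H-chromen-4-one, via dimethyl acetal 9 (not isolated), via 2-methoxyisoflavanone 10 (not isolated)
Conditions: PhI(OH)OTs (1.1 equiv), MeOH, 40 °C; then 3 M aq HCl, 60 °C, one pot
Reagents that add atoms: methanol, CO (supplies the methoxy groups of 9 and 10; none of its atoms stays in 11)
Why: The electrophilic trivalent iodine of PhI(OH)OTs adds to the enone C=C while methanol attacks Cβ, which is benzylic to the donor-rich ring B, so that a Cα–iodine bond and a Cβ–OMe bond result. Iodobenzene then leaves Cα with help from the neighbouring aryl group: C6' bridges to a phenonium ion whose charge is carried by O1' (para) and the C5' methoxy group (ortho), and opening of the bridge with push from the β-methoxy oxygen forms the C3–C6' bond and, after capture of a second methanol, acetal 9. Warming with aqueous HCl ionises 9 to an oxocarbenium ion, which the 2'-hydroxyl attacks in a 6-exo-trig closure (O1–C2, ring C) to give 10, and β-elimination of methanol from 10 gives the pyranone 11. The closest known reaction type is the oxidative rearrangement of chalcones to 1,2-diaryl-3,3-dimethoxypropan-1-ones with trivalent thallium or trivalent iodine reagents, followed by acid cyclisation to isoflavones. The stereocentres of 9 and 10 are uncontrolled and vanish in 11, which has none. Aryl migration must outrun attack of the phenol oxygen on Cα or Cβ (aurone or flavanone formation) and oxidation of ring A; the ortho/para oxygen pattern of ring B secures the first, and the chelated, acyl-deactivated phenol together with only a slight excess of oxidant secures the second.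

Step 7
Reactants: 11 7-(benzyloxy)-5-methoxy-3-(5-methoxy-2,2-dimethylchroman-6-yl)-4H-chromen-4-one
Product: 13 7-(benzyloxy)-5-methoxy-3-(5-methoxy-2,2-dimethylchroman-6-yl)chroman-4-ol (racemic cis/trans mixture), via isoflavanone 12 (not isolated)
Conditions: NaBH4 (4 equiv), THF–EtOH (1:1), 0 °C to rt
Reagents that add atoms: none
Why: Conjugate hydride addition to the vinylogous ester gives 12 after protonation and 1,2-reduction of its ketone gives 13, the standard borohydride reduction of isoflavones to isoflavan-4-ols, and the new centres C3 and C4 are left uncontrolled because step 8 removes both.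

Step 8
Reactants: 13 7-(benzyloxy)-5-methoxy-3-(5-methoxy-2,2-dimethylchroman-6-yl)chroman-4-ol
Product: 14 7-(benzyloxy)-5-methoxy-3-(5-methoxy-2,2-dimethylchroman-6-yl)-2H-chromene
Conditions: p-TsOH·H2O (5 mol %), toluene (dilute), 60 °C
Reagents that add atoms: none
Why: In this acid-catalysed E1 dehydration, ionisation at C4 is eased by O1 and the 5-methoxy group (ortho) and the 7-benzyloxy group (para), and loss of H3 from either diastereomer gives the stilbene-type C3=C4 bond conjugated with rings A and B.

Step 9
Reactants: 14 7-(benzyloxy)-5-methoxy-3-(5-methoxy-2,2-dimethylchroman-6-yl)-2H-chromene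
Product: 16 7-(benzyloxy)-5-methoxy-3-(5-methoxy-2,2-dimethylchroman-6-yl)-2H-chromen-2-one, via lactol 15 (not isolated)
Conditions: DDQ (2.3 equiv), 1,4-dioxane–H2O (20:1), rt
Reagents that add atoms: water, O
Why: DDQ abstracts hydride from C2–H, which is allylic and α to O1, to give an isoflavylium ion stabilised by the 5- and 7-oxygens; water adds at C2 to racemic lactol 15 and a second hydride abstraction gives the lactone, the same dehydrogenative oxidation that turns 3-aryl-2H-chromenes of the pterocarpene type into coumestans, while the aryl benzyl ether and the ring D methylenes react far more slowly at room temperature.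

Step 10
Reactants: 16 7-(benzyloxy)-5-methoxy-3-(5-methoxy-2,2-dimethylchroman-6-yl)-2H-chromen-2-one
Product: 17 7-hydroxy-5-methoxy-3-(5-methoxy-2,2-dimethylchroman-6-yl)-2H-chromen-2-one (CNP0139207.0)
Conditions: H2 (1 atm), 10% Pd/C, EtOAc–MeOH, rt
Reagents that add atoms: none
Why: Catalytic hydrogenolysis of the benzylic C–O bond is much faster than saturation of the trisubstituted, aryl-conjugated C3=C4 bond of the coumarin, and no other reducible group is present.

Compound list
1 | 2,4-dihydroxybenzaldehyde | O=Cc1ccc(O)cc1O | starting material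
2 | 3-methylbut-2-enal | CC(C)=CC=O | starting material
3 | 5-hydroxy-2,2-dimethyl-2H-chromene-6-carbaldehyde | O=Cc1ccc2OC(C)(C)C=Cc2c1O | intermediate
4 | 5-hydroxy-2,2-dimethylchroman-6-carbaldehyde | O=Cc1ccc2OC(C)(C)CCc2c1O | intermediate
5 | 5-methoxy-2,2-dimethylchroman-6-carbaldehyde | COc1c(C=O)ccc2OC(C)(C)CCc12 | intermediate
6 | 1-(2,4-dihydroxy-6-methoxyphenyl)ethan-1-one | CC(=O)c1c(O)cc(O)cc1OC | starting material
7 | 1-[4-(benzyloxy)-2-hydroxy-6-methoxyphenyl]ethan-1-one | CC(=O)c1c(O)cc(OCc2ccccc2)cc1OC | intermediate
8 | (E)-1-[4-(benzyloxy)-2-hydroxy-6-methoxyphenyl]-3-(5-methoxy-2,2-dimethylchroman-6-yl)prop-2-en-1-one | COc1cc(OCc2ccccc2)cc(O)c1C(=O)/C=C/c1ccc2OC(C)(C)CCc2c1OC | intermediate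
9 | 1-[4-(benzyloxy)-2-hydroxy-6-methoxyphenyl]-3,3-dimethoxy-2-(5-methoxy-2,2-dimethylchroman-6-yl)propan-1-one (racemic, formed in the flask) | COc1cc(OCc2ccccc2)cc(O)c1C(=O)C(C(OC)OC)c1ccc2OC(C)(C)CCc2c1OC | intermediate
10 | 7-(benzyloxy)-2,5-dimethoxy-3-(5-methoxy-2,2-dimethylchroman-6-yl)chroman-4-one (racemic diastereomer mixture, formed in the flask) | COC1Oc2cc(OCc3ccccc3)cc(OC)c2C(=O)C1c1ccc2OC(C)(C)CCc2c1OC | intermediate
11 | 7-(benzyloxy)-5-methoxy-3-(5-methoxy-2,2-dimethylchroman-6-yl)-4H-chromen-4-one | COc1cc(OCc2ccccc2)cc2occ(-c3ccc4OC(C)(C)CCc4c3OC)c(=O)c12 | intermediate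
12 | 7-(benzyloxy)-5-methoxy-3-(5-methoxy-2,2-dimethylchroman-6-yl)chroman-4-one (racemic, formed in the flask) | COc1cc(OCc2ccccc2)cc2OCC(c3ccc4OC(C)(C)CCc4c3OC)C(=O)c12 | intermediate
13 | 7-(benzyloxy)-5-methoxy-3-(5-methoxy-2,2-dimethylchroman-6-yl)chroman-4-ol (racemic cis/trans mixture) | COc1cc(OCc2ccccc2)cc2OCC(c3ccc4OC(C)(C)CCc4c3OC)C(O)c12 | intermediate
14 | 7-(benzyloxy)-5-methoxy-3-(5-methoxy-2,2-dimethylchroman-6-yl)-2H-chromene | COc1cc(OCc2ccccc2)cc2OCC(c3ccc4OC(C)(C)CCc4c3OC)=Cc12 | intermediate
15 | 7-(benzyloxy)-5-methoxy-3-(5-methoxy-2,2-dimethylchroman-6-yl)-2H-chromen-2-ol (racemic, formed in the flask) | COc1cc(OCc2ccccc2)cc2OC(O)C(c3ccc4OC(C)(C)CCc4c3OC)=Cc12 | intermediate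
16 | 7-(benzyloxy)-5-methoxy-3-(5-methoxy-2,2-dimethylchroman-6-yl)-2H-chromen-2-one | COc1cc(OCc2ccccc2)cc2oc(=O)c(-c3ccc4OC(C)(C)CCc4c3OC)cc12 | intermediate
17 | 7-hydroxy-5-methoxy-3-(5-methoxy-2,2-dimethylchroman-6-yl)-2H-chromen-2-one | COc1c(-c2cc3c(OC)cc(O)cc3oc2=O)ccc2c1CCC(C)(C)O2 | target

Total step count: 10.
Longest linear sequence: 9 steps (1, 2, 3, 5, 6, 7, 8, 9, 10).

Steps most likely to fail

Step 6. Instead of aryl migration, the free phenol oxygen may displace iodine at Cα or add to Cβ, or the oxidant may attack the electron-rich phenol ring. The fallback closes the ring first and shifts the aryl group second. From 8, NaOAc in refluxing EtOH should close ring C by intramolecular oxa-Michael addition to 7-(benzyloxy)-5-methoxy-2-(5-methoxy-2,2-dimethylchroman-6-yl)chroman-4-one F1, in which the phenol is tied up as an ether. PhI(OAc)2 with catalytic H2SO4 in HC(OMe)3 then iodinates the enol ether of F1 at C3. Ring B shifts from C2 to C3 as iodobenzene leaves, and loss of a proton gives 11, where the route is rejoined.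

Step 9. The isoflavylium ion may be hydrated at C4 instead of C2, which leads back towards the isoflavone oxidation pattern. The oxidation may also stall after the first hydride abstraction, or surplus DDQ may dehydrogenate ring D. The fallback separates the two oxidation events and gives each its own oxidant. From 14, Ph3C BF4 in CH2Cl2 abstracts the C2 hydride. The product, 7-(benzyloxy)-5-methoxy-3-(5-methoxy-2,2-dimethylchroman-6-yl)chromenylium tetrafluoroborate F2, is precipitated with ether and isolated. Aqueous NaHCO3 in THF should hydrate F2 at the more electrophilic and less hindered C2 to give lactol 15. MnO2 in CH2Cl2, an oxidant for allylic alcohols that leaves the ring D methylenes alone, then takes 15 to 16.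

Step 7. Ring C may open under the basic conditions at the isoflavanone stage (retro-oxa-Michael) with irreversible reduction of the opened enone, or the reduction may stall at the hindered, electron-rich ketone next to the 5-methoxy group. The fallback uses ring opening on purpose and rebuilds ring C directly at the lactone level, keeping the C3–C6' bond made in step 6.
- From 11, KOH in aqueous EtOH at reflux adds hydroxide at C2, opens the pyranone and cleaves formate. This gives 1-[4-(benzyloxy)-2-hydroxy-6-methoxyphenyl]-2-(5-methoxy-2,2-dimethylchroman-6-yl)ethan-1-one F3.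
- NaH and diethyl carbonate in toluene at reflux acylate F3 and cyclise it to 7-(benzyloxy)-4-hydroxy-5-methoxy-3-(5-methoxy-2,2-dimethylchroman-6-yl)-2H-chromen-2-one F4.
- Tf2O and Et3N in CH2Cl2 convert F4 into 7-(benzyloxy)-5-methoxy-3-(5-methoxy-2,2-dimethylchroman-6-yl)-2-oxo-2H-chromen-4-yl trifluoromethanesulfonate F5.
- Reduction of F5 with Pd(PPh3)4, HCO2H and Et3N in DMF at 60 °C replaces the triflate by hydrogen without touching the benzyl ether and gives 16, so steps 8 and 9 are bypassed as well.

Further compounds
F1 | step 6 | 7-(benzyloxy)-5-methoxy-2-(5-methoxy-2,2-dimethylchroman-6-yl)chroman-4-one (racemic) | COc1cc(OCc2ccccc2)cc2OC(CC(=O)c12)c1ccc2OC(C)(C)CCc2c1OC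
F2 | step 9 | 7-(benzyloxy)-5-methoxy-3-(5-methoxy-2,2-dimethylchroman-6-yl)chromenylium tetrafluoroborate | COc1cc(OCc2ccccc2)cc2[o+]cc(-c3ccc4OC(C)(C)CCc4c3OC)cc12.F[B-](F)(F)F
F3 | step 7 | 1-[4-(benzyloxy)-2-hydroxy-6-methoxyphenyl]-2-(5-methoxy-2,2-dimethylchroman-6-yl)ethan-1-one | COc1cc(OCc2ccccc2)cc(O)c1C(=O)Cc1ccc2OC(C)(C)CCc2c1OC
F4 | step 7 | 7-(benzyloxy)-4-hydroxy-5-methoxy-3-(5-methoxy-2,2-dimethylchroman-6-yl)-2H-chromen-2-one | COc1cc(OCc2ccccc2)cc2oc(=O)c(-c3ccc4OC(C)(C)CCc4c3OC)c(O)c12
F5 | step 7 | 7-(benzyloxy)-5-methoxy-3-(5-methoxy-2,2-dimethylchroman-6-yl)-2-oxo-2H-chromen-4-yl trifluoromethanesulfonate | COc1cc(OCc2ccccc2)cc2oc(=O)c(-c3ccc4OC(C)(C)CCc4c3OC)c(OS(=O)(=O)C(F)(F)F)c12
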